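**Plan**

- Retrosynthesis: the two acetates and both epoxides are removed first (double Sharpless epoxidation of a bis-allylic diol). Then the ring C–C bond between the ketone carbon and the ring CH2 that separates it from the spiro-epoxide carbon is cut.
- Enabling feature: with the spiro epoxide as an alkene, the ketone C, this CH2, the ring sp2 carbon, the exocyclic carbon and its CH2–O form a C(=O)–CH2–C=C–CH2–O array. Binding the O to the ketone carbon as an ester gives a 12-membered lactone holding nine ring carbons, with the tenth outside as CH2SO2Ph. A transannular 1,5 O-to-C acyl shift contracts it to the ten-membered carbocycle.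
- Forward: ynoate carbocupration/allylation (tetrasubstituted alkene), Wittig (trisubstituted alkene) and Still–Gennari olefination (Z-enoate) build an open-chain seco acid. Mitsunobu closure gives the 12-ring, the acyl shift gives the ten-membered enone, and desulfonylation, desilylation, epoxidation and acetylation finish.
- Stereochemistry: the alkene geometries are set in the chain (syn-carbocupration, E-selective Wittig, Z-selective olefination), and the lactone bridge keeps CH2O cis to the new ring CH2. All four stereocentres come from D-(−)-diethyl tartrate in two syn epoxidations of allylic alcohols.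

Key step: step 16

Remark: L-(+)-tartrate is taken to give the 2S epoxy alcohol at the CH2OH-bearing carbon of a primary allylic alcohol; the target is R at both such carbons, hence D-(−)-tartrate. Locants in the names of 33 and 34 follow germacrane numbering.

**Route**

Step 1
Reactants: 1 tert-butyldimethyl(prop-2-yn-1-yloxy)silane; 2 methyl chloroformate
Product: 4 methyl 4-[(tert-butyldimethylsilyl)oxy]but-2-ynoate, via lithium acetylide 3 (not isolated)
Conditions: n-BuLi, THF, −78 °C; then ClCO2Me, −78 to 0 °C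
Reagents that add atoms: none
Why: Deprotonation of the terminal alkyne and C-acylation of the lithium acetylide by the chloroformate is the standard ynoate synthesis (acetylide acylation), with no stereocentre involved.

Step 2
Reactants: 4 methyl 4-[(tert-butyldimethylsilyl)oxy]but-2-ynoate; 5 allyl bromide
Product: 7 methyl (2Z)-4-[(tert-butyldimethylsilyl)oxy]-3-methyl-2-(prop-2-en-1-yl)but-2-enoate, via lithium alkenyl(methyl)cuprate 6 (not isolated)
Conditions: Me2CuLi (from MeLi and CuI), THF, −78 °C; then allyl bromide, HMPA, −78 to −30 °C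
Reagents that add atoms: lithium dimethylcuprate, [Li+].C[Cu-]C
Why: Conjugate addition of the methylcuprate to the ynoate is a syn-carbocupration, and the α-cuprio acrylate should be allylated with retention at low temperature, so that methyl and allyl end up cis and the ester cis to the CH2OSi group (carbocupration–alkylation of alkynoates).

Step 3
Reactants: 7 methyl (2Z)-4-[(tert-butyldimethylsilyl)oxy]-3-methyl-2-(prop-2-en-1-yl)but-2-enoate
Product: 8 (2Z)-4-[(tert-butyldimethylsilyl)oxy]-3-methyl-2-(prop-2-en-1-yl)but-2-en-1-ol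
Conditions: i-Bu2AlH, CH2Cl2, −78 °C
Reagents that add atoms: none
Why: i-Bu2AlH reduces the conjugated ester to the primary allylic alcohol (1,2-reduction) and should leave the silyl ether and both alkenes untouched.

Step 4
Reactants: 8 (2Z)-4-[(tert-butyldimethylsilyl)oxy]-3-methyl-2-(prop-2-en-1-yl)but-2-en-1-ol
Product: 10 tert-butyldimethyl{[(2Z)-2-methyl-3-[(phenylsulfonyl)methyl]hexa-2,5-dien-1-yl]oxy}silane, via allylic mesylate 9 (not isolated)
Conditions: MsCl, Et3N, CH2Cl2, −20 °C; then PhSO2Na, NaI (cat.), DMF, rt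
Reagents that add atoms: sodium benzenesulfinate, [Na+].[O-]S(=O)c1ccccc1
Why: The allylic mesylate is displaced by the sulfinate at sulfur (SN2 S-alkylation) to give the allyl sulfone, and the fully substituted γ-carbon should block SN2′ attack so that the alkene geometry is kept.

Step 5
Reactants: 10 tert-butyldimethyl{[(2Z)-2-methyl-3-[(phenylsulfonyl)methyl]hexa-2,5-dien-1-yl]oxy}silane
Product: 12 (3Z)-5-[(tert-butyldimethylsilyl)oxy]-4-methyl-3-[(phenylsulfonyl)methyl]pent-3-enal, via vicinal diol 11 (not isolated)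
Conditions: OsO4 (cat.), NMO, acetone–H2O, rt; then NaIO4, rt
Reagents that add atoms: N-methylmorpholine N-oxide (oxygen source through OsO4), C[N+]1([O-])CCOCC1
Why: OsO4 should dihydroxylate the unhindered monosubstituted alkene much faster than the tetrasubstituted one, and periodate cleaves the diol to the aldehyde (two-stage Lemieux–Johnson-type cleavage).

Step 6
Reactants: 13 ethyl (triphenyl-λ5-phosphanylidene)acetate; 5 allyl bromide
Product: 15 ethyl 2-(triphenyl-λ5-phosphanylidene)pent-4-enoate, via phosphonium bromide 14 (not isolated)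
Conditions: CHCl3, reflux; then aq. NaOH, CH2Cl2, rt
Reagents that add atoms: none
Why: C-alkylation of the ester-stabilised ylide by allyl bromide and deprotonation of the phosphonium salt gives the α-allyl ylide (ylide alkylation).

Step 7
Reactants: 12 (3Z)-5-[(tert-butyldimethylsilyl)oxy]-4-methyl-3-[(phenylsulfonyl)methyl]pent-3-enal; 15 ethyl 2-(triphenyl-λ5-phosphanylidene)pent-4-enoate
Product: 16 ethyl (2E,5Z)-7-[(tert-butyldimethylsilyl)oxy]-6-methyl-5-[(phenylsulfonyl)methyl]-2-(prop-2-en-1-yl)hepta-2,5-dienoate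
Conditions: CH2Cl2, 40 °C
Reagents that add atoms: none
Why: Wittig olefination with an α-substituted ester-stabilised ylide is E-selective, which should place the ester trans and the allyl group cis to the new chain, and the neutral conditions should spare the β,γ-unsaturated aldehyde from conjugation.

Step 8
Reactants: 16 ethyl (2E,5Z)-7-[(tert-butyldimethylsilyl)oxy]-6-methyl-5-[(phenylsulfonyl)methyl]-2-(prop-2-en-1-yl)hepta-2,5-dienoate
Product: 17 (2E,5Z)-7-[(tert-butyldimethylsilyl)oxy]-6-methyl-5-[(phenylsulfonyl)methyl]-2-(prop-2-en-1-yl)hepta-2,5-dien-1-ol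
Conditions: i-Bu2AlH, CH2Cl2, −78 °C
Reagents that add atoms: none
Why: 1,2-Reduction of the enoate by i-Bu2AlH gives the allylic alcohol, the sulfone and the silyl ether being inert at this temperature.

Step 9
Reactants: 17 (2E,5Z)-7-[(tert-butyldimethylsilyl)oxy]-6-methyl-5-[(phenylsulfonyl)methyl]-2-(prop-2-en-1-yl)hepta-2,5-dien-1-ol
Product: 18 (2E,5Z)-1-[(tert-butyldiphenylsilyl)oxy]-7-[(tert-butyldimethylsilyl)oxy]-6-methyl-5-[(phenylsulfonyl)methyl]-2-(prop-2-en-1-yl)hepta-2,5-diene
Conditions: TBDPSCl, imidazole, DMF, rt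
Reagents that add atoms: tert-butyl(chloro)diphenylsilane, CC(C)(C)[Si](Cl)(c1ccccc1)c1ccccc1
Why: Silylation of the only free hydroxyl with the more acid-stable TBDPS group (silyl ether formation) allows the later selective removal of the TBS ether.

Step 10
Reactants: 18 (2E,5Z)-1-[(tert-butyldiphenylsilyl)oxy]-7-[(tert-butyldimethylsilyl)oxy]-6-methyl-5-[(phenylsulfonyl)methyl]-2-(prop-2-en-1-yl)hepta-2,5-diene
Product: 20 (4E,7Z)-4-{[(tert-butyldiphenylsilyl)oxy]methyl}-9-[(tert-butyldimethylsilyl)oxy]-8-methyl-7-[(phenylsulfonyl)methyl]nona-4,7-dien-1-ol, via B-alkyl-9-BBN adduct 19 (not isolated)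
Conditions: 9-BBN, THF, 0 °C to rt; then 30% H2O2, aq. NaOH, 0 °C
Reagents that add atoms: hydrogen peroxide, OO
Why: 9-BBN should hydroborate only the monosubstituted terminal alkene, in the anti-Markovnikov sense, and oxidation of the borane gives the primary alcohol (hydroboration–oxidation).

Step 11
Reactants: 20 (4E,7Z)-4-{[(tert-butyldiphenylsilyl)oxy]methyl}-9-[(tert-butyldimethylsilyl)oxy]-8-methyl-7-[(phenylsulfonyl)methyl]nona-4,7-dien-1-ol
Product: 21 (4E,7Z)-4-{[(tert-butyldiphenylsilyl)oxy]methyl}-9-[(tert-butyldimethylsilyl)oxy]-8-methyl-7-[(phenylsulfonyl)methyl]nona-4,7-dienal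
Conditions: Dess–Martin periodinane, NaHCO3, CH2Cl2, rt
Reagents that add atoms: none
Why: Dess–Martin oxidation converts the primary alcohol into the aldehyde under buffered conditions that tolerate the silyl ethers, the sulfone and the alkenes.

Step 12
Reactants: 21 (4E,7Z)-4-{[(tert-butyldiphenylsilyl)oxy]methyl}-9-[(tert-butyldimethylsilyl)oxy]-8-methyl-7-[(phenylsulfonyl)methyl]nona-4,7-dienal; 22 ethyl 2-[bis(2,2,2-trifluoroethoxy)phosphoryl]propanoate
Product: 24 ethyl (2Z,6E,9Z)-6-{[(tert-butyldiphenylsilyl)oxy]methyl}-11-[(tert-butyldimethylsilyl)oxy]-2,10-dimethyl-9-[(phenylsulfonyl)methyl]undeca-2,6,9-trienoate, via potassium phosphonate 23 (not isolated)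
Conditions: KN(SiMe3)2, 18-crown-6, THF, −78 °C (anion preformed, then 21)
Reagents that add atoms: none
Why: Still–Gennari olefination with the bis(trifluoroethyl) phosphonate should give the (Z)-2-methyl-2-enoate under kinetic control, and the preformed phosphonate anion is too weak a base to deprotonate the sulfone.

Step 13
Reactants: 24 ethyl (2Z,6E,9Z)-6-{[(tert-butyldiphenylsilyl)oxy]methyl}-11-[(tert-butyldimethylsilyl)oxy]-2,10-dimethyl-9-[(phenylsulfonyl)methyl]undeca-2,6,9-trienoate
Product: 25 ethyl (2Z,6E,9Z)-6-{[(tert-butyldiphenylsilyl)oxy]methyl}-11-hydroxy-2,10-dimethyl-9-[(phenylsulfonyl)methyl]undeca-2,6,9-trienoate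
Conditions: PPTS (cat.), MeOH, rt
Reagents that add atoms: none
Why: Acid-catalysed methanolysis should cleave the primary TBS ether while the TBDPS ether survives (selective desilylation).

Step 14
Reactants: 25 ethyl (2Z,6E,9Z)-6-{[(tert-butyldiphenylsilyl)oxy]methyl}-11-hydroxy-2,10-dimethyl-9-[(phenylsulfonyl)methyl]undeca-2,6,9-trienoate
Product: 26 (2Z,6E,9Z)-6-{[(tert-butyldiphenylsilyl)oxy]methyl}-11-hydroxy-2,10-dimethyl-9-[(phenylsulfonyl)methyl]undeca-2,6,9-trienoic acid
Conditions: LiOH·H2O, THF–MeOH–H2O, 40 °C; then 1 M HCl to pH 4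
Reagents that add atoms: lithium hydroxide, [Li+].[OH-]
Why: Saponification of the ethyl ester should leave the Z-enoate geometry, the sulfone and the TBDPS ether untouched (ester hydrolysis).

Step 15
Reactants: 26 (2Z,6E,9Z)-6-{[(tert-butyldiphenylsilyl)oxy]methyl}-11-hydroxy-2,10-dimethyl-9-[(phenylsulfonyl)methyl]undeca-2,6,9-trienoic acid
Product: 27 (3Z,7E,10Z)-7-{[(tert-butyldiphenylsilyl)oxy]methyl}-3,11-dimethyl-10-[(phenylsulfonyl)methyl]-1-oxacyclododeca-3,7,10-trien-2-one
Conditions: PPh3, DIAD, toluene–THF (0.003 M, slow addition of 26), 0 °C to rt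
Reagents that add atoms: none
Why: Mitsunobu macrolactonisation activates the primary allylic alcohol and not the acid, so the (Z)-2-methyl-enoic acid is never turned into an isomerisation-prone acyl derivative, and SN2 attack of the carboxylate under high dilution should close the 12-membered ring (SN2′ is blocked by the fully substituted γ-carbon).

Step 16
Reactants: 27 (3Z,7E,10Z)-7-{[(tert-butyldiphenylsilyl)oxy]methyl}-3,11-dimethyl-10-[(phenylsulfonyl)methyl]-1-oxacyclododeca-3,7,10-trien-2-one
Product: 30 (2Z,6E,9Z)-6-{[(tert-butyldiphenylsilyl)oxy]methyl}-9-(1-hydroxypropan-2-ylidene)-2-methyl-10-(phenylsulfonyl)cyclodeca-2,6-dien-1-one (racemic at the sulfonyl carbon), via lithiated sulfone 28 (not isolated), via bicyclic lithium hemiketalate 29 (not isolated)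
Conditions: LiN(SiMe3)2 (2.5 equiv), THF (0.01 M), −78 to 0 °C; aq. NH4Cl
Reagents that add atoms: none
Why: LiN(SiMe3)2 deprotonates the CH2 flanked by the sulfone and the tetrasubstituted alkene, the carbanion adds to the lactone carbonyl that the ring holds next to it (CH2SO2Ph and CH2O are cis on the alkene) to give the bicyclic hemiketalate 29, and this collapses with cleavage of the acyl C–O bond, so that the O–CH2–C(CH3)= bridge leaves the ring (12 to 10 atoms) and ends as the free allylic alcohol while the β-keto sulfone is drained as its enolate. The closest known reaction types are the Claisen-type C-acylation of α-sulfonyl carbanions by esters and lactones and the Baker–Venkataraman 1,5 O-to-C acyl shift. The ten-membered carbocycle is closed transannularly, by a 6-exo-trig addition across the twelve-membered ring followed by opening of the six-membered hemiketal ring. The only new stereocentre (the carbon bearing the sulfone) is uncontrolled and is erased in step 17, while the geometry of the three alkenes is conserved because none of their carbons takes part. The step needs the 1,2-addition to outrun 1,4-elimination of the allylic carboxylate from the same carbanion, γ-attack, conjugate addition to the enoate and intermolecular condensation; the lithium counter-ion, −78 °C and the six-membered transition state should favour the acyl shift, γ-attack and conjugate addition would need four- and eight-membered transition states, and dilution suppresses the intermolecular path.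

Step 17
Reactants: 30 (2Z,6E,9Z)-6-{[(tert-butyldiphenylsilyl)oxy]methyl}-9-(1-hydroxypropan-2-ylidene)-2-methyl-10-(phenylsulfonyl)cyclodeca-2,6-dien-1-one
Product: 31 (2Z,6E,9Z)-6-{[(tert-butyldiphenylsilyl)oxy]methyl}-9-(1-hydroxypropan-2-ylidene)-2-methylcyclodeca-2,6-dien-1-one
Conditions: SmI2 (2.5 equiv), THF–MeOH, −78 °C
Reagents that add atoms: none
Why: SmI2 cleaves the C–S bond of the β-keto sulfone by electron transfer, and kinetic α-protonation of the samarium dienolate by methanol should give the β,γ-unsaturated ketone without moving the tetrasubstituted alkene into conjugation (reductive desulfonylation).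

Step 18
Reactants: 31 (2Z,6E,9Z)-6-{[(tert-butyldiphenylsilyl)oxy]methyl}-9-(1-hydroxypropan-2-ylidene)-2-methylcyclodeca-2,6-dien-1-one
Product: 32 (2Z,6E,9Z)-6-(hydroxymethyl)-9-(1-hydroxypropan-2-ylidene)-2-methylcyclodeca-2,6-dien-1-one
Conditions: HF·pyridine, pyridine, THF, 0 °C to rt
Reagents that add atoms: none
Why: Buffered HF·pyridine removes the TBDPS ether without base, so the β,γ-unsaturated ketone should not isomerise (fluoride desilylation).

Step 19
Reactants: 32 (2Z,6E,9Z)-6-(hydroxymethyl)-9-(1-hydroxypropan-2-ylidene)-2-methylcyclodeca-2,6-dien-1-one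
Product: 33 (1(10)Z,4R,5R,7S,11R)-4,5:7,11-diepoxy-12,15-dihydroxygermacr-1(10)-en-9-one
Conditions: Ti(OiPr)4, D-(−)-diethyl tartrate, t-BuOOH (anhydrous, decane), 4 Å MS, CH2Cl2, −20 °C; aq. citric acid work-up
Reagents that add atoms: tert-butyl hydroperoxide, CC(C)(C)OO
Why: In this double Sharpless asymmetric epoxidation the titanium tartrate complex epoxidises only the two allylic alcohols (the enone alkene has no directing hydroxyl and is electron-poor), D-(−)-diethyl tartrate should deliver oxygen to the face that makes both CH2OH-bearing epoxide carbons R, and syn addition to the ring alkene (CH2OH trans to the ring CH2 on the other alkene carbon) and to the exocyclic alkene (CH2OH cis to the CH2 next to the ketone) then fixes the ring CH as R and the spiro carbon as S.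

Step 20
Reactants: 33 (1(10)Z,4R,5R,7S,11R)-4,5:7,11-diepoxy-12,15-dihydroxygermacr-1(10)-en-9-one
Product: 34 CNP0185847.2, (1(10)Z,4R,5R,7S,11R)-12,15-diacetoxy-4,5:7,11-diepoxygermacr-1(10)-en-9-one
Conditions: Ac2O, pyridine, DMAP (cat.), CH2Cl2, 0 °C
Reagents that add atoms: acetic anhydride, CC(=O)OC(C)=O
Why: Acetylation of the two primary alcohols under mild base with DMAP catalysis should leave the base-sensitive β,γ-epoxy ketone intact (ester formation).

**Compound list**

1 | tert-butyldimethyl(prop-2-yn-1-yloxy)silane | C#CCO[Si](C)(C)C(C)(C)C | starting material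
2 | methyl chloroformate | COC(=O)Cl | starting material
3 | lithium acetylide of 1 | [Li]C#CCO[Si](C)(C)C(C)(C)C | intermediate (not isolated)
4 | methyl 4-[(tert-butyldimethylsilyl)oxy]but-2-ynoate | COC(=O)C#CCO[Si](C)(C)C(C)(C)C | intermediate
5 | allyl bromide | C=CCBr | starting material
6 | lithium alkenyl(methyl)cuprate (Cu cis to the new methyl) | COC(=O)/C([Cu-]C)=C(/C)CO[Si](C)(C)C(C)(C)C.[Li+] | intermediate (not isolated)
7 | methyl (2Z)-4-[(tert-butyldimethylsilyl)oxy]-3-methyl-2-(prop-2-en-1-yl)but-2-enoate | COC(=O)/C(CC=C)=C(/C)CO[Si](C)(C)C(C)(C)C | intermediate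
8 | (2Z)-4-[(tert-butyldimethylsilyl)oxy]-3-methyl-2-(prop-2-en-1-yl)but-2-en-1-ol | OC/C(CC=C)=C(/C)CO[Si](C)(C)C(C)(C)C | intermediate
9 | methanesulfonate of 8 | CS(=O)(=O)OC/C(CC=C)=C(/C)CO[Si](C)(C)C(C)(C)C | intermediate (not isolated)
10 | tert-butyldimethyl{[(2Z)-2-methyl-3-[(phenylsulfonyl)methyl]hexa-2,5-dien-1-yl]oxy}silane | O=S(=O)(C/C(CC=C)=C(/C)CO[Si](C)(C)C(C)(C)C)c1ccccc1 | intermediate
11 | (4Z)-6-[(tert-butyldimethylsilyl)oxy]-5-methyl-4-[(phenylsulfonyl)methyl]hex-4-ene-1,2-diol (racemic) | O=S(=O)(C/C(CC(O)CO)=C(/C)CO[Si](C)(C)C(C)(C)C)c1ccccc1 | intermediate (not isolated)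
12 | (3Z)-5-[(tert-butyldimethylsilyl)oxy]-4-methyl-3-[(phenylsulfonyl)methyl]pent-3-enal | O=S(=O)(C/C(CC=O)=C(/C)CO[Si](C)(C)C(C)(C)C)c1ccccc1 | intermediate
13 | ethyl (triphenyl-λ5-phosphanylidene)acetate | CCOC(=O)C=P(c1ccccc1)(c1ccccc1)c1ccccc1 | starting material
14 | (1-ethoxy-1-oxopent-4-en-2-yl)triphenylphosphonium bromide | CCOC(=O)C(CC=C)[P+](c1ccccc1)(c1ccccc1)c1ccccc1.[Br-] | intermediate (not isolated)
15 | ethyl 2-(triphenyl-λ5-phosphanylidene)pent-4-enoate | CCOC(=O)C(CC=C)=P(c1ccccc1)(c1ccccc1)c1ccccc1 | intermediate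
16 | ethyl (2E,5Z)-7-[(tert-butyldimethylsilyl)oxy]-6-methyl-5-[(phenylsulfonyl)methyl]-2-(prop-2-en-1-yl)hepta-2,5-dienoate | CCOC(=O)/C(CC=C)=C/C/C(CS(=O)(=O)c1ccccc1)=C(\C)CO[Si](C)(C)C(C)(C)C | intermediate
17 | (2E,5Z)-7-[(tert-butyldimethylsilyl)oxy]-6-methyl-5-[(phenylsulfonyl)methyl]-2-(prop-2-en-1-yl)hepta-2,5-dien-1-ol | OC/C(CC=C)=C/C/C(CS(=O)(=O)c1ccccc1)=C(\C)CO[Si](C)(C)C(C)(C)C | intermediate
18 | (2E,5Z)-1-[(tert-butyldiphenylsilyl)oxy]-7-[(tert-butyldimethylsilyl)oxy]-6-methyl-5-[(phenylsulfonyl)methyl]-2-(prop-2-en-1-yl)hepta-2,5-diene | CC(C)(C)[Si](OC/C(CC=C)=C/C/C(CS(=O)(=O)c1ccccc1)=C(\C)CO[Si](C)(C)C(C)(C)C)(c1ccccc1)c1ccccc1 | intermediate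
19 | B-alkyl-9-BBN adduct of 18 (boron on the terminal carbon) | CC(C)(C)[Si](OC/C(CCCB1C2CCCC1CCC2)=C/C/C(CS(=O)(=O)c1ccccc1)=C(\C)CO[Si](C)(C)C(C)(C)C)(c1ccccc1)c1ccccc1 | intermediate (not isolated)
20 | (4E,7Z)-4-{[(tert-butyldiphenylsilyl)oxy]methyl}-9-[(tert-butyldimethylsilyl)oxy]-8-methyl-7-[(phenylsulfonyl)methyl]nona-4,7-dien-1-ol | CC(C)(C)[Si](OC/C(CCCO)=C/C/C(CS(=O)(=O)c1ccccc1)=C(\C)CO[Si](C)(C)C(C)(C)C)(c1ccccc1)c1ccccc1 | intermediate
21 | (4E,7Z)-4-{[(tert-butyldiphenylsilyl)oxy]methyl}-9-[(tert-butyldimethylsilyl)oxy]-8-methyl-7-[(phenylsulfonyl)methyl]nona-4,7-dienal | CC(C)(C)[Si](OC/C(CCC=O)=C/C/C(CS(=O)(=O)c1ccccc1)=C(\C)CO[Si](C)(C)C(C)(C)C)(c1ccccc1)c1ccccc1 | intermediate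
22 | ethyl 2-[bis(2,2,2-trifluoroethoxy)phosphoryl]propanoate | CCOC(=O)C(C)P(=O)(OCC(F)(F)F)OCC(F)(F)F | starting material
23 | potassium salt of 22 (phosphonate carbanion) | CCOC(=O)[C-](C)P(=O)(OCC(F)(F)F)OCC(F)(F)F.[K+] | intermediate (not isolated)
24 | ethyl (2Z,6E,9Z)-6-{[(tert-butyldiphenylsilyl)oxy]methyl}-11-[(tert-butyldimethylsilyl)oxy]-2,10-dimethyl-9-[(phenylsulfonyl)methyl]undeca-2,6,9-trienoate | CCOC(=O)/C(C)=C\CC/C(CO[Si](c1ccccc1)(c1ccccc1)C(C)(C)C)=C\C/C(CS(=O)(=O)c1ccccc1)=C(\C)CO[Si](C)(C)C(C)(C)C | intermediate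
25 | ethyl (2Z,6E,9Z)-6-{[(tert-butyldiphenylsilyl)oxy]methyl}-11-hydroxy-2,10-dimethyl-9-[(phenylsulfonyl)methyl]undeca-2,6,9-trienoate | CCOC(=O)/C(C)=C\CC/C(CO[Si](c1ccccc1)(c1ccccc1)C(C)(C)C)=C\C/C(CS(=O)(=O)c1ccccc1)=C(\C)CO | intermediate
26 | (2Z,6E,9Z)-6-{[(tert-butyldiphenylsilyl)oxy]methyl}-11-hydroxy-2,10-dimethyl-9-[(phenylsulfonyl)methyl]undeca-2,6,9-trienoic acid | OC(=O)/C(C)=C\CC/C(CO[Si](c1ccccc1)(c1ccccc1)C(C)(C)C)=C\C/C(CS(=O)(=O)c1ccccc1)=C(\C)CO | intermediate
27 | (3Z,7E,10Z)-7-{[(tert-butyldiphenylsilyl)oxy]methyl}-3,11-dimethyl-10-[(phenylsulfonyl)methyl]-1-oxacyclododeca-3,7,10-trien-2-one | C1C/C=C(C)\C(=O)OC/C(C)=C(CS(=O)(=O)c2ccccc2)/C/C=C1/CO[Si](c2ccccc2)(c2ccccc2)C(C)(C)C | intermediate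
28 | α-lithio sulfone of 27 | C1C/C=C(C)\C(=O)OC/C(C)=C(C([Li])S(=O)(=O)c2ccccc2)/C/C=C1/CO[Si](c2ccccc2)(c2ccccc2)C(C)(C)C | intermediate (not isolated)
29 | bicyclic lithium hemiketalate (six-membered O-containing ring bridging the ten-membered ring) | C1C/C=C(C)\C2(O[Li])OC/C(C)=C(C2S(=O)(=O)c3ccccc3)/C/C=C1/CO[Si](c3ccccc3)(c3ccccc3)C(C)(C)C | intermediate (not isolated)
30 | (2Z,6E,9Z)-6-{[(tert-butyldiphenylsilyl)oxy]methyl}-9-(1-hydroxypropan-2-ylidene)-2-methyl-10-(phenylsulfonyl)cyclodeca-2,6-dien-1-one (racemic at C10) | C1C/C=C(C)\C(=O)C(S(=O)(=O)c2ccccc2)/C(=C(/C)CO)C/C=C1/CO[Si](c2ccccc2)(c2ccccc2)C(C)(C)C | intermediate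
31 | (2Z,6E,9Z)-6-{[(tert-butyldiphenylsilyl)oxy]methyl}-9-(1-hydroxypropan-2-ylidene)-2-methylcyclodeca-2,6-dien-1-one | C1C/C=C(C)\C(=O)C/C(=C(/C)CO)C/C=C1/CO[Si](c2ccccc2)(c2ccccc2)C(C)(C)C | intermediate
32 | (2Z,6E,9Z)-6-(hydroxymethyl)-9-(1-hydroxypropan-2-ylidene)-2-methylcyclodeca-2,6-dien-1-one | C1C/C=C(C)\C(=O)C/C(=C(/C)CO)C/C=C1/CO | intermediate
33 | (1(10)Z,4R,5R,7S,11R)-4,5:7,11-diepoxy-12,15-dihydroxygermacr-1(10)-en-9-one | OC[C@]12CC/C=C(/C)C(=O)C[C@]3(C[C@H]1O2)O[C@]3(C)CO | intermediate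
34 | CNP0185847.2, (1(10)Z,4R,5R,7S,11R)-12,15-diacetoxy-4,5:7,11-diepoxygermacr-1(10)-en-9-one | CC(=O)OC[C@]12CC/C=C(/C)C(=O)C[C@]3(C[C@H]1O2)O[C@]3(C)COC(C)=O | target

**Summary**

Total step count: 20. Longest linear sequence: 19 steps (steps 1–5 and 7–20; step 6 is a one-step branch).

The three steps most likely to fail:

1. Step 16. The lithiated allyl sulfone may lose the allylic carboxylate by 1,4-elimination (ring opening to a sulfonyl diene) faster than it adds to the carbonyl, or it may condense intermolecularly. The fallback sets out from 26 and comes back at 30. Compound 26 is coupled with MeNH(OMe)·HCl (EDC·HCl, HOBt, i-Pr2NEt, CH2Cl2) to give the hydroxy Weinreb amide F1. LiN(SiMe3)2 (3.3 equiv) in THF at high dilution, −78 to 0 °C, then closes the ten-membered ring directly by C-acylation of the sulfonyl carbanion. The CH2O oxygen is then an alkoxide that cannot leave, and the product is 30.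

2. Step 19. Oxygen transfer to the hindered tetrasubstituted alkene may be slow, with titanium-promoted opening or β-elimination of the β,γ-epoxy ketone during the long reaction and loss of facial control at the second site. The fallback sets out from 32 and comes back at 33, and it separates the two epoxidations. Ti(OiPr)4/D-(−)-diethyl tartrate with one equivalent of t-BuOOH at −25 °C should epoxidise only the faster, trisubstituted allylic alcohol and give the mono-epoxy diol F2. The tetrasubstituted alkene is then epoxidised under ligand control with VO(OiPr)3, a chiral bis-hydroxamic acid ligand (the enantiomer matching the facial sense of D-tartrate) and aqueous t-BuOOH in toluene at 0 °C, without a strong Lewis acid, to give 33.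

3. Step 15. Oligomerisation, N-alkylation of the reduced azodicarboxylate, or 1,4-elimination from the oxyphosphonium salt of the allylic alcohol may compete with ring closure. The fallback sets out from 26 and comes back at 27, and it moves the activation from the alcohol to the acid. Shiina macrolactonisation (2-methyl-6-nitrobenzoic anhydride, DMAP, Et3N, CH2Cl2, slow addition, rt) through the mixed anhydride F3 should give 27. The allylic C–O bond is never turned into a leaving group, at the price of watching the Z-enoate for isomerisation.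

**Further compounds**

F1 | step 16 | (2Z,6E,9Z)-6-{[(tert-butyldiphenylsilyl)oxy]methyl}-11-hydroxy-N-methoxy-N,2,10-trimethyl-9-[(phenylsulfonyl)methyl]undeca-2,6,9-trienamide | CON(C)C(=O)/C(C)=C\CC/C(CO[Si](c1ccccc1)(c1ccccc1)C(C)(C)C)=C\C/C(CS(=O)(=O)c1ccccc1)=C(\C)CO
F2 | step 19 | (1(10)Z,4R,5R,7(11)Z)-4,5-epoxy-12,15-dihydroxygermacra-1(10),7(11)-dien-9-one | OC[C@]12CC/C=C(/C)C(=O)C/C(C[C@H]1O2)=C(/C)CO
F3 | step 15 | mixed anhydride of 26 with 2-methyl-6-nitrobenzoic acid | Cc1cccc([N+](=O)[O-])c1C(=O)OC(=O)/C(C)=C\CC/C(CO[Si](c1ccccc1)(c1ccccc1)C(C)(C)C)=C\C/C(CS(=O)(=O)c1ccccc1)=C(\C)CO
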